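The earlier runs and the new flask are calculated with made-up constants; scatter was added.

Start from how slow the gamma run has become by its end: between its last two readings it adds 11.7 mM in 46.0 min, yet its product stands at 34.8% of the starting material charged, and starting material is the limiting reagent, with partner charged at 900 mM against 300 mM.

in all of them: partner 900 mM

| charge | starting material | catalyst | time |
|---|---|---|---|
| gamma | 300 mM | 6.00 mM |  |
| eta | 150 mM | 6.00 mM |  |
| delta | 300 mM | 9.00 mM |  |
| epsilon | 300 mM | 12.0 mM | 84 min |

| gamma run: time / min | gamma run: [product] / mM | eta run: time / min | eta run: [product] / mM | delta run: time / min | delta run: [product] / mM |
|---|---|---|---|---|---|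
| 3.4 | 24.0 | 3.4 | 15.9 | 3.4 | 39.6 |
| 7.5 | 41.2 | 7.5 | 26.6 | 7.5 | 62.8 |
| 17 | 71.4 | 17 | 48.0 | 17 | 94.8 |
| 38 | 92.7 | 38 | 63.5 | 38 | 116.1 |
| 84 | 104.4 | 84 | 73.3 | 84 | 127.2 |

(readings scatter by 2 mM)

1. order of the initial rate in [catalyst], near the charge of the gamma run, the rate being that where two percent of its starting material are product
2. order of the initial rate in [starting material], near the charge of the gamma run, the rate being that where two percent of its starting material are product (one fixed amount of product, the same in the runs compared)
3. product in the epsilon run at 84 min, as a share of the starting material charged

- Overall: starting material + partner -> product, with catalyst as catalyst.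
- Constant volume, constant temperature.
- A reading of a species includes what of it is bound.
- An order is taken over about fifteen percent of the charge, up and down.

Read the last row of each run against its charge, and carry one quantity through the reading: the load, the charge of starting material divided by the charge of catalyst, 25.0 in the epsilon run. Take gamma first, with a load of 50.0 and a share at its last reading of 34.8%. Go on to delta, which puts more catalyst on the same starting material, for a load of 33.3 and a share of 42.4%. End with eta, which keeps gamma's catalyst on half the starting material, for a load of 25.0 and a share of 48.9%, so the share climbs as the load falls, whichever charge was changed.

Reckon this as a race of lifetimes, which is my own reading: assuming orders near one, a molecule of starting material lasts on the way to product for a time going as one over c(catalyst), while eta's share, higher than gamma's, suggests a second loss whose lifetime goes as one over c(starting material). At this partner charge and temperature, the loss lifetimes inside one product lifetime then count as the load times a constant. Now look at epsilon, which has twice eta's starting material and twice its catalyst, so both lifetimes shorten together and the load stays equal to eta's. Treating eta's last reading as the end of its course, although the eta run still added 9.80 mM after 38 min, my reckoning therefore puts epsilon at eta's 48.9%, with a scatter of 1.33% on that reading.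

The forecast, on other grounds, says 47%, holding that “product rises about logarithmically with catalyst”, and gives orders of 1.1 in catalyst and 0.6 in starting material.

The flask gives orders of 1.1 and 0.89, the second above the forecast's, and 48.9% for epsilon.

    catalyst + starting material ⇌ catalyst-substrate complex (18.54 L mol⁻¹ min⁻¹, 25.02 min⁻¹)
    catalyst-substrate complex + partner → product + catalyst (115.2 L mol⁻¹ min⁻¹)
    2 starting material → homo dimer (0.3006 L mol⁻¹ min⁻¹)
    2 partner ⇌ idle reagent dimer, settled at all times (32.10 L mol⁻¹)

The second runner in the race is the step from 2 starting material to homo dimer, which uses no catalyst and whose first half-life by this step alone, at epsilon's charge, is 5.54 min. That step is the main reason the epsilon run stands short of full conversion at 84 min: in the run with it taken away, at the same load of 25.0, epsilon's product reaches 99.6% of its charge.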